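**Plan**

1. Retrosynthetic cuts: the two acetates; C13=C14 (olefination of a C13 methyl ketone); C9–C11 (carbonyl addition at C9 with 1,3-oxygen transposition to C7, later removed to leave C7=C8); the 2,3-cis-diol back to a C2=C3 alkene; then ring A at C3–C4; finally C10–C1 and C10–CH3 (enolate alkylations).
2. Enabling feature: ring B with its C8 methyl and C7=C8, together with C4 and its two methyls on C5, is a p-menthane. It is therefore (S)-carvone, whose isopropenyl carbon is C4 and whose ring ketone is C9.
3. Forward order: carvone supplies ring B and is alkylated twice at the future C10 (methyl, then a silylpropargyl arm). Ring A is closed last, when protonation of the isopropenyl group gives the C4 cation and a (Z)-vinylsilane captures it.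
4. After ring closure: osmylation of C2=C3, side-chain addition at C9, enone transposition, dissolving-metal reduction with enolate trapping, and chain extension to the E-enoic acid.
5. Stereochemistry: C5 is bought with (S)-carvone; C10 comes from alkylation anti to the isopropenyl group; C2 and C3 from osmylation anti to the axial C10 and C4 methyls; C9 from axial protonation; C13=C14 from an E-selective olefination.

Key step: step 4

Remark on conventions: labdane numbering is used for the decalin carbons of all intermediates, "syn" and "anti" refer to the face of the C10 methyl, and the target is an enantio-labdane, which is why the (S)-antipode of carvone is needed.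

**Route**

Step 1
Reactants: 1 (S)-(+)-carvone
Product: 3 (5S)-2,6-dimethyl-5-(prop-1-en-2-yl)cyclohex-2-en-1-one (6-methylcarvone; mixture of C6 epimers), via carvone lithium dienolate 2 (not isolated)
Conditions: LiN(i-Pr)2 (1.1 equiv), THF, −78 °C; then MeI, −78 to 0 °C
Reagents that add atoms: iodomethane, CI
Why: Kinetic deprotonation of carvone at the only sp3 α-carbon gives the cross-conjugated lithium dienolate, whose C-methylation is a standard enolate alkylation; the new centre is re-enolised in step 2, so its configuration does not matter.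

Step 2
Reactants: 3 6-methylcarvone; 4 3-bromo-1-(trimethylsilyl)prop-1-yne
Product: 6 (5R,6R)-2,6-dimethyl-5-(prop-1-en-2-yl)-6-[3-(trimethylsilyl)prop-2-yn-1-yl]cyclohex-2-en-1-one (propargyl arm trans to the isopropenyl group), via lithium enolate of 6-methylcarvone 5 (not isolated)
Conditions: LiN(i-Pr)2, THF, −78 to 0 °C; then DMPU, 4, −78 °C to rt
Reagents that add atoms: none
Why: In this enolate alkylation the reactive propargylic bromide should enter anti to the neighbouring isopropenyl group (1,2-induction), which sets the quaternary future C10 with the methyl cis and the three-carbon arm trans to the C5 substituent; the silyl cap suppresses allenyl products.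

Step 3
Reactants: 6 silylalkyne
Product: 7 (5R,6R)-2,6-dimethyl-5-(prop-1-en-2-yl)-6-[(2Z)-3-(trimethylsilyl)prop-2-en-1-yl]cyclohex-2-en-1-one
Conditions: H2 (1 atm), Pd on CaCO3 poisoned with Pb(OAc)2, quinoline, hexane/EtOAc, rt
Reagents that add atoms: none
Why: cis-Semihydrogenation of the silylalkyne over poisoned palladium should give the (Z)-vinylsilane, the geometry that a six-membered ring requires, without touching the 1,1-disubstituted alkene or the enone.

Step 4
Reactants: 7 (Z)-vinylsilane
Product: 8 (4aR,8aR)-2,5,5,8a-tetramethyl-4a,5,8,8a-tetrahydronaphthalen-1(4H)-one (trans-fused; labdane numbering C2=C3 and C7=C8 and C9=O)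
Conditions: CF3CO2H (5 equiv), CH2Cl2, −20 to 0 °C
Reagents that add atoms: none
Why: Trifluoroacetic acid protonates the isopropenyl group in the Markovnikov sense, so the future C4 becomes a tertiary cation that already carries both methyl groups; the silicon-bearing carbon of the (Z)-vinylsilane (future C3) attacks it, and the β-silyl cation at C2 loses the silyl group to trifluoroacetate, which returns the double bond to C2=C3. This is a vinylsilane-terminated cation–olefin cyclization, the closest relatives being proton-initiated polyene cyclizations with silicon-directed termination. Ring A closes in the 6-endo-trig mode through the C3–C4 bond, favoured over 5-exo attack through C2 by the β-silicon effect, since the alternative would give a destabilised α-silyl cation. No new stereocentre arises because C4 bears two methyl groups, and the trans ring fusion is inherited from the trans relation of the C10 arm and the C5 substituent set in step 2, both equatorial on ring B in a chair-like transition state. The step needs protonation of the isopropenyl group in preference to the vinylsilane (protodesilylation) and the enone, which the higher basicity of the 1,1-disubstituted alkene and the electron-poor enone should secure, and it needs the alkene to appear only at C2=C3, which loss of silicon instead of a proton secures.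

Step 5
Reactants: 8 bicyclic dienone
Product: 9 (4aR,6R,7S,8aR)-6,7-dihydroxy-2,5,5,8a-tetramethyl-4a,5,6,7,8,8a-hexahydronaphthalen-1(4H)-one (2,3-cis-diol anti to the C10 methyl)
Conditions: OsO4 (2 mol %), N-methylmorpholine N-oxide, acetone/H2O, rt
Reagents that add atoms: osmium tetroxide, O=[Os](=O)(=O)=O; N-methylmorpholine N-oxide, C[N+]1([O-])CCOCC1
Why: In this catalytic syn-dihydroxylation the isolated C2=C3 alkene should react in preference to the electron-poor enone alkene, and from the face opposite the axial C10 methyl and the axial C4 methyl, which sets C2 and C3 together by substrate control.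

Step 6
Reactants: 9 diol
Product: 10 2,3-O-isopropylidene acetal of 9 (cis-fused dioxolane on C2/C3; ring B 7-en-9-one)
Conditions: Me2C(OMe)2, pyridinium p-toluenesulfonate (cat.), acetone, rt
Reagents that add atoms: 2,2-dimethoxypropane, COC(C)(C)OC
Why: Acetonide formation of a cis-1,2-diol is routine and protects both hydroxyls against the organometallic, oxidative and dissolving-metal steps that follow.

Step 7
Reactants: 10 acetonide enone; 11 but-3-en-1-ylmagnesium bromide
Product: 12 9-(but-3-en-1-yl)-9-hydroxy-7-ene 2,3-acetonide (tertiary allylic alcohol; butenyl group expected anti to the C10 methyl)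
Conditions: 11, CeCl3 (anhydrous), THF, −78 to 0 °C; aq. NH4Cl
Reagents that add atoms: none
Why: The weakly basic organocerium reagent should add 1,2 to the hindered C9 ketone without enolisation, reduction or conjugate addition; the carbinol configuration is erased in step 8 and is of no consequence.

Step 8
Reactants: 12 tertiary allylic alcohol
Product: 13 9-(but-3-en-1-yl)-8-en-7-one 2,3-acetonide (transposed enone)
Conditions: pyridinium chlorochromate [C5H5NH][CrO3Cl], 4 Å molecular sieves, CH2Cl2, rt
Reagents that add atoms: none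
Why: Oxidative 1,3-transposition of a tertiary allylic alcohol (chromate ester, [3,3] shift, oxidation) moves the oxygen from C9 to C7 and places the side chain on the sp2 carbon C9.

Step 9
Reactants: 13 transposed enone
Product: 15 9-(but-3-en-1-yl)-7-en-7-yl trifluoromethanesulfonate 2,3-acetonide (H9 anti to the C10 methyl), via lithium C7 enolate 14 (not isolated)
Conditions: Li (2.2 equiv), t-BuOH (1 equiv), NH3(l)/THF, −78 °C; evaporate NH3; then PhNTf2, THF, −78 to 0 °C
Reagents that add atoms: N-phenylbis(trifluoromethanesulfonimide), O=S(=O)(N(c1ccccc1)S(=O)(=O)C(F)(F)F)C(F)(F)F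
Why: In this dissolving-metal conjugate reduction the β-carbon C9 is protonated axially, anti to the C10 methyl, which leaves the side chain equatorial and syn (stereoelectronic control); the regiospecific C7=C8 lithium enolate is then trapped on oxygen as the enol triflate.

Step 10
Reactants: 15 enol triflate
Product: 16 (2S,3R,5S,9R,10S)-2,3-isopropylidenedioxy-14,15-dinorlabda-7,13(16)-diene
Conditions: Pd(OAc)2 (5 mol %), PPh3, Et3N, HCO2H, DMF, 60 °C
Reagents that add atoms: none
Why: Palladium-catalysed formate reduction of an enol triflate replaces the C–O bond by C–H and fixes the trisubstituted alkene at C7=C8.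

Step 11
Reactants: 16 diene
Product: 17 (2S,3R,5S,9R,10S)-2,3-isopropylidenedioxy-14,15-dinorlabd-7-en-13-one
Conditions: PdCl2 (10 mol %), CuCl, O2 (1 atm), DMF/H2O, rt
Reagents that add atoms: water, O
Why: Wacker oxidation converts the terminal alkene into the methyl ketone in the Markovnikov sense, while the trisubstituted ring alkene should stay inert.

Step 12
Reactants: 17 methyl ketone; 18 triethyl phosphonoacetate
Product: 19 ethyl (2S,3R,5S,9R,10S,13E)-2,3-isopropylidenedioxylabda-7,13-dien-15-oate
Conditions: NaH, THF, 0 °C to reflux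
Reagents that add atoms: none
Why: Horner–Wadsworth–Emmons olefination of the unhindered methyl ketone should favour the E-enoate, with the larger chain trans to the ester; any minor Z isomer would be removed by chromatography.

Step 13
Reactants: 19 ethyl ester acetonide
Product: 21 (2S,3R,5S,9R,10S,13E)-2,3-dihydroxylabda-7,13-dien-15-oic acid, via lithium carboxylate acetonide 20 (not isolated)
Conditions: LiOH, THF/MeOH/H2O, 50 °C; then aq. HCl (pH 1), rt
Reagents that add atoms: lithium hydroxide, [Li+].[OH-]
Why: Saponification followed by mild aqueous acid hydrolysis of the acetonide in the same flask should free the acid and the diol without moving either double bond.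

Step 14
Reactants: 21 dihydroxy acid
Product: 23 (2S,3R,5S,9R,10S,13E)-2,3-diacetoxylabda-7,13-dien-15-oic acid (CNP0321684.1), via mixed acetic anhydride 22 (not isolated)
Conditions: Ac2O, pyridine, 4-(dimethylamino)pyridine (cat.), rt; then H2O/THF, rt
Reagents that add atoms: acetic anhydride, CC(=O)OC(C)=O
Why: Nucleophile-catalysed acetylation esterifies both the equatorial C2 and the hindered axial C3 hydroxyl, and the mixed anhydride formed at the carboxyl group is hydrolysed back to the acid in the aqueous stage.

**Compound list**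

1 | (S)-(+)-carvone, (5S)-2-methyl-5-(prop-1-en-2-yl)cyclohex-2-en-1-one | CC1=CC[C@@H](CC1=O)C(C)=C | starting material
2 | carvone lithium dienolate (O–Li on the former carbonyl, cross-conjugated) | C1=C(O[Li])C(C)=CC[C@@H]1C(C)=C | intermediate
3 | (5S)-2,6-dimethyl-5-(prop-1-en-2-yl)cyclohex-2-en-1-one (6-methylcarvone, C6 epimers) | CC1C(=O)C(C)=CC[C@@H]1C(C)=C | intermediate
4 | 3-bromo-1-(trimethylsilyl)prop-1-yne | C[Si](C)(C)C#CCBr | starting material
5 | lithium enolate of 6-methylcarvone | CC1=C(O[Li])C(C)=CC[C@@H]1C(C)=C | intermediate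
6 | (5R,6R)-2,6-dimethyl-5-(prop-1-en-2-yl)-6-[3-(trimethylsilyl)prop-2-yn-1-yl]cyclohex-2-en-1-one | C[Si](C)(C)C#CC[C@@]1(C)C(=O)C(C)=CC[C@@H]1C(C)=C | intermediate
7 | (5R,6R)-2,6-dimethyl-5-(prop-1-en-2-yl)-6-[(2Z)-3-(trimethylsilyl)prop-2-en-1-yl]cyclohex-2-en-1-one | C[Si](C)(C)/C=C\C[C@@]1(C)C(=O)C(C)=CC[C@@H]1C(C)=C | intermediate
8 | (4aR,8aR)-2,5,5,8a-tetramethyl-4a,5,8,8a-tetrahydronaphthalen-1(4H)-one | C1=CC(C)(C)[C@H]2CC=C(C)C(=O)[C@]2(C)C1 | intermediate
9 | (4aR,6R,7S,8aR)-6,7-dihydroxy-2,5,5,8a-tetramethyl-4a,5,6,7,8,8a-hexahydronaphthalen-1(4H)-one | O[C@H]1C[C@@]2(C)C(=O)C(C)=CC[C@@H]2C(C)(C)[C@H]1O | intermediate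
10 | 2,3-O-isopropylidene acetal of 9 | CC1(C)O[C@H]2C[C@@]3(C)C(=O)C(C)=CC[C@@H]3C(C)(C)[C@H]2O1 | intermediate
11 | but-3-en-1-ylmagnesium bromide | C=CCC[Mg]Br | starting material
12 | 9-(but-3-en-1-yl)-9-hydroxy-7-ene 2,3-acetonide (butenyl anti to the C10 methyl) | CC1(C)O[C@H]2C[C@@]3(C)[C@@](O)(CCC=C)C(C)=CC[C@@H]3C(C)(C)[C@H]2O1 | intermediate
13 | 9-(but-3-en-1-yl)-8-en-7-one 2,3-acetonide | CC1(C)O[C@H]2C[C@@]3(C)C(CCC=C)=C(C)C(=O)C[C@@H]3C(C)(C)[C@H]2O1 | intermediate
14 | lithium C7 enolate (C7=C8; H9 anti to the C10 methyl) | CC1(C)O[C@H]2C[C@@]3(C)[C@H](CCC=C)C(C)=C(O[Li])C[C@@H]3C(C)(C)[C@H]2O1 | intermediate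
15 | 9-(but-3-en-1-yl)-7-en-7-yl trifluoromethanesulfonate 2,3-acetonide | CC1(C)O[C@H]2C[C@@]3(C)[C@H](CCC=C)C(C)=C(OS(=O)(=O)C(F)(F)F)C[C@@H]3C(C)(C)[C@H]2O1 | intermediate
16 | (2S,3R,5S,9R,10S)-2,3-isopropylidenedioxy-14,15-dinorlabda-7,13(16)-diene | CC1(C)O[C@H]2C[C@@]3(C)[C@H](CCC=C)C(C)=CC[C@@H]3C(C)(C)[C@H]2O1 | intermediate
17 | (2S,3R,5S,9R,10S)-2,3-isopropylidenedioxy-14,15-dinorlabd-7-en-13-one | CC1(C)O[C@H]2C[C@@]3(C)[C@H](CCC(C)=O)C(C)=CC[C@@H]3C(C)(C)[C@H]2O1 | intermediate
18 | triethyl phosphonoacetate | CCOC(=O)CP(=O)(OCC)OCC | starting material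
19 | ethyl (2S,3R,5S,9R,10S,13E)-2,3-isopropylidenedioxylabda-7,13-dien-15-oate | CC1(C)O[C@H]2C[C@@]3(C)[C@H](CC/C(C)=C/C(=O)OCC)C(C)=CC[C@@H]3C(C)(C)[C@H]2O1 | intermediate
20 | lithium (13E)-2,3-isopropylidenedioxylabda-7,13-dien-15-oate | CC1(C)O[C@H]2C[C@@]3(C)[C@H](CC/C(C)=C/C(=O)O[Li])C(C)=CC[C@@H]3C(C)(C)[C@H]2O1 | intermediate
21 | (2S,3R,5S,9R,10S,13E)-2,3-dihydroxylabda-7,13-dien-15-oic acid | O[C@H]1C[C@@]2(C)[C@H](CC/C(C)=C/C(=O)O)C(C)=CC[C@@H]2C(C)(C)[C@H]1O | intermediate
22 | mixed acetic anhydride of the 2,3-diacetate | CC(=O)O[C@H]1C[C@@]2(C)[C@H](CC/C(C)=C/C(=O)OC(C)=O)C(C)=CC[C@@H]2C(C)(C)[C@H]1OC(C)=O | intermediate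
23 | (2S,3R,5S,9R,10S,13E)-2,3-diacetoxylabda-7,13-dien-15-oic acid (CNP0321684.1) | CC(=O)O[C@H]1C[C@@]2(C)[C@H](CC/C(C)=C/C(=O)O)C(C)=CC[C@@H]2C(C)(C)[C@H]1OC(C)=O | target

**Step count and risks**

Total step count: 14. Longest linear sequence: 14 steps, from (S)-carvone.

The three steps most likely to fail:

Step 4. The cation may be lost in three ways: protodesilylation of the vinylsilane before it cyclises; elimination and reprotonation at C5, which would erode the ring-fusion configuration; or capture by the C9 carbonyl oxygen. The fallback closes ring A without a carbocation; it leaves the route at 6 and rejoins it at 8. AgNO3 (cat.) and N-iodosuccinimide in DMF would exchange the alkynyl silyl group for iodine to give the 1-iodoalkyne F1. Diimide, generated from 2-nitrobenzenesulfonohydrazide and Et3N, would reduce it cis to the (Z)-vinyl iodide F2. Pd(OAc)2, PPh3, HCO2Na and Et4NCl in DMF at 80 °C would then effect a reductive Heck cyclization: oxidative addition, 6-exo-trig carbopalladation of the isopropenyl group (C3–C4 bond, quaternary C4), and formate reduction of the resulting alkylpalladium, which has no β-hydrogen, so that its CH2 becomes the second C4 methyl.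

Step 9. The dissolving-metal reduction may over-reduce the ketone or the terminal alkene, the hindered tetrasubstituted enolate may be trapped incompletely, or C9 may be protonated on the wrong face. The fallback leaves the route at 13 and rejoins it at 16, replacing steps 9 and 10. NaBH4 and CeCl3·7H2O in MeOH (Luche reduction, axial hydride delivery on the anti face) should give the allylic alcohol F3 with the C7 hydroxyl syn to the C10 methyl. A reductive 1,3-transposition would follow (PPh3, diethyl azodicarboxylate, 2-nitrobenzenesulfonohydrazide, THF, −30 °C to rt). Mitsunobu displacement with inversion gives the N-allyl sulfonylhydrazine F4, loss of sulfinic acid gives the allylic diazene F5, and its retro-ene loss of N2 delivers hydrogen to C9 on the anti face while the double bond moves to C7=C8.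

Step 12. The olefination of the methyl ketone may show poor E/Z selectivity, and the isomers may be hard to separate. The fallback builds the trisubstituted alkene stereospecifically; it leaves the route at 17 and rejoins it at 19. Kinetic enolisation towards the methyl group and phosphorylation (LiN(i-Pr)2; ClP(O)(OEt)2, THF, −78 °C) would give the enol phosphate F6, which further LiN(i-Pr)2 eliminates to the terminal alkyne F7. Zirconium-catalysed syn-carboalumination (Me3Al, (C5H5)2ZrCl2, CH2Cl2) would give the (E)-alkenylalane F8, and acylation with ethyl chloroformate, with retention at the alkenyl carbon, would give 19 as one alkene isomer.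

Further compounds
F1 | step 4 | (5R,6R)-6-(3-iodoprop-2-yn-1-yl)-2,6-dimethyl-5-(prop-1-en-2-yl)cyclohex-2-en-1-one | IC#CC[C@@]1(C)C(=O)C(C)=CC[C@@H]1C(C)=C
F2 | step 4 | (5R,6R)-6-[(2Z)-3-iodoprop-2-en-1-yl]-2,6-dimethyl-5-(prop-1-en-2-yl)cyclohex-2-en-1-one | I/C=C\C[C@@]1(C)C(=O)C(C)=CC[C@@H]1C(C)=C
F3 | step 9 | 9-(but-3-en-1-yl)-8-en-7-ol 2,3-acetonide (C7 hydroxyl syn to the C10 methyl) | CC1(C)O[C@H]2C[C@@]3(C)C(CCC=C)=C(C)[C@H](O)C[C@@H]3C(C)(C)[C@H]2O1
F4 | step 9 | N-(C7-allyl)-N-(2-nitrobenzenesulfonyl)hydrazine (nitrogen at C7 anti to the C10 methyl) | CC1(C)O[C@H]2C[C@@]3(C)C(CCC=C)=C(C)[C@@H](N(N)S(=O)(=O)c4ccccc4[N+](=O)[O-])C[C@@H]3C(C)(C)[C@H]2O1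
F5 | step 9 | C7 allylic diazene (nitrogen anti to the C10 methyl) | CC1(C)O[C@H]2C[C@@]3(C)C(CCC=C)=C(C)[C@@H](N=N)C[C@@H]3C(C)(C)[C@H]2O1
F6 | step 12 | diethyl enol phosphate of 17 (terminal C=CH2) | CC1(C)O[C@H]2C[C@@]3(C)[C@H](CCC(=C)OP(=O)(OCC)OCC)C(C)=CC[C@@H]3C(C)(C)[C@H]2O1
F7 | step 12 | 9-(but-3-yn-1-yl)-7-ene 2,3-acetonide (terminal alkyne) | CC1(C)O[C@H]2C[C@@]3(C)[C@H](CCC#C)C(C)=CC[C@@H]3C(C)(C)[C@H]2O1
F8 | step 12 | (E)-alkenyl(dimethyl)alane (aluminium on C14) | CC1(C)O[C@H]2C[C@@]3(C)[C@H](CC/C(C)=C/[Al](C)C)C(C)=CC[C@@H]3C(C)(C)[C@H]2O1
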